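Remark on the chemistry: SEM stands for 2-(trimethylsilyl)ethoxymethyl and "SEM-oxy" for the group OCH2OCH2CH2SiMe3. The target has no stereocentre; the stereocentres that occur in fallback compounds and in the alternatives are racemic, with one enantiomer drawn.

## Analysis of the target

The target is a flavonol, a 4H-chromen-4-one. Benzo ring A (C4a to C8a) carries OH at C5, OMe at C6 and OH at C7. Pyranone ring C carries OH at C3, and C2 bears the para-substituted phenyl ring B, whose 4'-oxygen is a prenyl (3-methylbut-2-enyl) ether.

There is no stereocentre and no stereogenic double bond, so the problems are regiochemistry and functional-group compatibility only.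

The aryl prenyl ether is the most delicate group. Acid cleaves or cyclises it, hydrogenation reduces it, zerovalent palladium with a nucleophile can ionise it, and strong heating triggers a Claisen rearrangement. The free 3-hydroxy-4-pyranone unit is oxidised by air under base.

The difficulty is the differentiation of five oxygens. The 6-methoxy group sits between two free hydroxyls, and the only other O-alkyl group is on O4', whereas direct alkylation of a free polyhydroxyflavone would go to the 7-hydroxyl first. Classical flavone syntheses from 2,4,6-trioxygenated aryl ketones can also deliver the 8-methoxy isomer, by closure on the wrong ortho oxygen or by Wessely–Moser equilibration.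

The strategy rests on C4: it is a single carbonyl carbon between C4a of ring A and C3. Ring C therefore divides into an ortho-iodophenol (C4a, C8a, O1), carbon monoxide (C4) and an arylacetylene (C3, C2, ring B). The iodophenol derives from a phenol with a mirror plane through its hydroxyl-bearing carbon and the methoxy-bearing carbon, which fixes the place of the 6-methoxy group.

## Retrosynthetic reasoning

**20 to 19.** The last operation is removal of three SEM groups from O3, O5 and O7 of 19. The prenyl ether tolerates neither acid nor hydrogen, so the hydroxyls travel in a group that leaves with fluoride under basic, non-reducing conditions. The forward step has to cleave three acetal C–O bonds without touching the allylic ether.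

**19 to 17 and 18.** The O4'–CH2 bond is cut to phenol 17 and prenyl bromide 18. Compound 17 has one free hydroxyl, so alkylation can go nowhere else. The prenyl group is introduced after every palladium and hydrogen step.

**17 to 16.** O4' is carried as a benzyl ether and unmasked by hydrogenolysis. Benzyl is orthogonal to SEM and survives strong base and the palladium–amine conditions of the ring construction, under which an allylic aryl ether would be at risk.

**16 to 15 and 2.** The acetal bond at O3 is cut back to flavonol 15 and SEM chloride 2. The 3- and 4'-hydroxyls are too similar in acidity to be told apart by alkylation, so O3 is masked before O4' is freed.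

**15 to 12.** The C3–O bond is cut back to C3–H. That hydrogen is the only acidic C–H next to the carbonyl, so metalation, trapping on boron and oxidation can install the oxygen. The gain is that the alkyne partner needs no oxygen at the future C3 and the ring-forming step gives the flavone oxidation level directly.

**12 to 6, 9 and 8.** This is the key disconnection: C4a–C4, C4–C3 and O1–C2 are cut, giving iodophenol 6, carbon monoxide 9 and alkyne 8. The cut is made here because C4 is a one-carbon unit and all three fragments are simple. Ring A arrives intact with its oxygen pattern and ring B with its para oxygen. The forward reaction has to couple the three components carbonylatively and then close ring C in the six-membered sense.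

**6 to 5.** The C–I bond is cut. Phenol 5 is symmetric, its para position is blocked, and its two ortho carbons are equivalent. Any mono-iodination gives 6, with the hydroxyl (future O1) para to the methoxy group (future C6).

**5 to 3, through boronate 4.** The C–O bond at the carbon meta to both SEM ethers is cut back to C–H. Electrophilic substitution of 3 would attack ortho and para to the ether oxygens and cannot reach this carbon. It is, however, the sterically most open C–H, which is what catalytic C–H borylation selects; oxidation of 4 then gives the phenol.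

**3 to 1 and 2.** Two O–C acetal bonds are cut. 2-Methoxyresorcinol 1 already holds the future 6-methoxy group between the future O5 and O7.

**8 to 7.** The triple bond is cut back to the aldehyde carbon of 7 by a one-carbon homologation, so the benzyl ether is bought ready-made.

## Alternatives that were turned down

**Alternative 1: ring A built last by a biomimetic Claisen-type cyclisation.**

- **Disconnection:** C4a–C5. The precursor A2 is a 4-pyranone with rings C and B complete, O3 as SEM ether and the prenyl ether in place. Its remaining ring carbon carries a CH2–CO–CH(OMe)–CO2Me chain.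
- **Forward key step:** a magnesium alkoxide in the parent alcohol forms the extended enolate, C4a attacks the ester carbonyl, and enolisation gives the aromatic ring A of A1.
- **For:** A1 is one fluoride step from the target. The 6-methoxy position is fixed by the chain. No hydrogenolysis, no palladium near the prenyl ether and no separate C3 oxygenation are needed.
- **Against:** the work moves into A2. It is a fully substituted pyranone with a differentiated 3-oxygen and an alpha-methoxy beta-keto ester chain, which means several C–C bond formations on enolisable polycarbonyl intermediates. The most acidic C–H of A2 lies between ketone and ester, not at the CH2 that must be deprotonated for the extended enolate. The alkoxide can also open the pyranone or cleave the keto ester by retro-Claisen reaction. Finally, the route constructs a benzene ring that can be bought.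
- **Comparison:** on protecting-group economy of the end game Alternative 1 is stronger (one SEM group instead of three, no benzyl-to-prenyl exchange). The chosen route offers ring A from a commercial arene in three steps, a convergent union, and risk confined to one step whose partners are quick to remake.

**Alternative 2: Parham-type closure of a dihydroflavonol, aromatised late.**

- **Disconnection:** C4–C4a at the flavanonol oxidation level. The precursor A4 is an aryl bromide (bromine at the future C4a) whose phenol oxygen is already bonded to the benzylic carbon of a 2-hydroxy-3-arylpropanoic N-methoxy-N-methylamide.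
- **Forward key step:** bromine–lithium exchange with an alkyllithium at low temperature, then attack of the aryllithium on the amide, closes ring C as the trans-3-hydroxychroman-4-one A3. A later dehydrogenation gives the flavonol.
- **For:** O3 comes from the chain, so no C–H oxidation is needed. The closure is a fast intramolecular acylation through a chelated tetrahedral intermediate. The prenyl ether can be present from the start.
- **Against:** two stereocentres (C2, C3) are set only to be erased on aromatisation. A4 needs an aryl–oxygen bond to a benzylic carbon from a hindered, di-ortho-substituted bromophenol. The free hydroxyl consumes base, and its alkoxide sits beta to an aryloxide leaving group. A3 is prone to base-induced retro-oxa-Michael ring opening and epimerisation. An extra oxidation compatible with the prenyl alkene is required, and the brominated ring A needs the same preparation as 6.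
- **Comparison:** Alternative 2 is as strong or stronger in placing O3 without lithiation and in the mildness of its closure (no pressure vessel). The chosen route offers the flavone oxidation level directly, no stereocentre at any stage, and fewer steps.

**Alternative 3: ring B by Diels–Alder reaction on a 2-ethynylchromone.**

- **Disconnection:** C1'–C2' and C5'–C6'. The partners are 2-ethynylchromone A6 (rings A and C with all three SEM-oxy groups) and diene A7.
- **Forward key step:** thermal [4+2] addition; the adduct loses its methoxy group as the alcohol and its silyl group and aromatises to phenol A5. A5 is the same compound as 17 of the chosen route.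
- **For:** the 4'-hydroxyl appears free and unique without a benzyl ether or hydrogenolysis. The polarisation of both partners points to the para phenol. The end game is identical.
- **Against:** the key step is spent on ring B, a plain para-disubstituted benzene that can be bought with its oxygen in place. The harder task stays unsolved, because A6 needs a chromone that already carries the 3-oxygen and a C2 alkynyl group. The alkyne is only weakly activated through the cross-conjugated, 3-oxygenated pyranone, so forcing conditions with a hydrolytically sensitive diene are likely, and the meta-phenol regiochemistry or addition to C2=C3 can intervene.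
- **Comparison:** Alternative 3 is stronger on the ring B protecting group and avoids C3 lithiation. The chosen route reaches 17 in seven linear steps from a commercial arene and forms three bonds of ring C, the ring that defines the flavone, in one operation.

Key step: step 5

## Route

Step 1
Reactants: 1 2-methoxyresorcinol (2-methoxybenzene-1,3-diol); 2 2-(trimethylsilyl)ethoxymethyl chloride (SEM chloride)
Product: 3 2-methoxy-1,3-bis(SEM-oxy)benzene
Conditions: NaH (2.4 equiv), 2 (2.3 equiv), DMF, 0 °C to rt
Reagents that add atoms: none
Why: Williamson-type O-alkylation of the two equivalent phenoxides with the chloromethyl ether. The acetal ethers are inert to the later boron, palladium, lithium amide and hydrogenation chemistry and leave with fluoride at the end.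

Step 2
Reactants: 3 2-methoxy-1,3-bis(SEM-oxy)benzene
Product: 5 4-methoxy-3,5-bis(SEM-oxy)phenol, via aryl pinacol boronate 4 (not isolated)
Conditions: [Ir(OMe)(cod)]2 (1.5 mol%), 4,4'-di-tert-butyl-2,2'-bipyridine (3 mol%), B2pin2 (1.0 equiv), THF, 80 °C; then 30% H2O2, aq NaOH, 0 °C
Reagents that add atoms: bis(pinacolato)diboron, CC1(C)OB(OC1(C)C)B1OC(C)(C)C(C)(C)O1 (supplies the boryl group of 4 only); hydrogen peroxide, OO (supplies the phenol oxygen of 5)
Why: Iridium-catalysed aromatic C–H borylation is sterically governed and should go to C5 of 3, the only ring C–H without an ortho substituent. Alkaline peroxide then converts the C–B bond into C–O by 1,2-shift of the aryl group from boron to oxygen in the same flask.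

Step 3
Reactants: 5 4-methoxy-3,5-bis(SEM-oxy)phenol
Product: 6 2-iodo-4-methoxy-3,5-bis(SEM-oxy)phenol
Conditions: N-iodosuccinimide (1.0 equiv), CH2Cl2, −20 to 0 °C, dark
Reagents that add atoms: N-iodosuccinimide, O=C1CCC(=O)N1I
Why: Electrophilic aromatic iodination of a very electron-rich phenol. The para position is blocked by the methoxy group and the two ortho carbons are the only ring C–H positions and are equivalent, so one equivalent of reagent at low temperature should give a single mono-iodide.

Step 4
Reactants: 7 4-(benzyloxy)benzaldehyde
Product: 8 1-(benzyloxy)-4-ethynylbenzene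
Conditions: dimethyl (1-diazo-2-oxopropyl)phosphonate (1.2 equiv), K2CO3 (2 equiv), MeOH, rt
Reagents that add atoms: dimethyl (1-diazo-2-oxopropyl)phosphonate, COP(=O)(OC)C(=[N+]=[N-])C(C)=O
Why: Ohira–Bestmann homologation. Methanolysis of the acetyl group frees the diazomethylphosphonate anion, which adds to the aldehyde; loss of dimethyl phosphate and dinitrogen gives an alkylidene carbene that rearranges to the terminal alkyne by 1,2-hydrogen shift.

Step 5
Reactants: 6 2-iodo-4-methoxy-3,5-bis(SEM-oxy)phenol; 8 1-(benzyloxy)-4-ethynylbenzene; 9 carbon monoxide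
Product: 12 2-[4-(benzyloxy)phenyl]-6-methoxy-5,7-bis(SEM-oxy)-4H-chromen-4-one, via ynone 10 (not isolated), via enaminone 11 (not isolated)
Conditions: PdCl2(PPh3)2 (5 mol%), Et2NH (solvent), CO (20 bar), 120 °C, autoclave
Reagents that add atoms: diethylamine, CCNCC (held only in intermediate 11 and released again on ring closure)
Why: Zerovalent palladium, formed from PdCl2(PPh3)2 by reduction in the amine–alkyne medium, adds oxidatively to the C–I bond of 6; CO inserts to give the aroyl-palladium species, and amine-assisted palladation of 8 followed by reductive elimination gives ynone 10, forming C4a–C4 and C4–C3. Diethylamine then adds to the triple bond of 10 to give enaminone 11, and the ortho-phenoxide displaces the amine at the beta carbon by addition–elimination, a 6-endo closure that forms O1–C2 and ring C. The closest known reaction type is the palladium-catalysed carbonylative annulation of ortho-iodophenols with terminal alkynes in a secondary amine, which gives flavones and chromones. No stereocentre is formed. The step needs carbonylative instead of direct alkyne coupling, and the CO pressure together with the two ortho substituents flanking the aryl–palladium bond should make CO insertion faster than coupling with the alkyne. It needs six- over five-membered closure, and the amine secures this because adduct 11 offers only C2 as electrophile, so the aurone path from direct attack on the ynone is bypassed. Ring A regiochemistry is not at stake: 6 comes from symmetric phenol 5 with its hydroxyl para to the methoxy group, so O1 ends para to C6 and an 8-methoxy isomer cannot arise. The SEM and benzyl ethers are inert to palladium, CO and amine, which is why ring B carries benzyl and not the allylic prenyl ether at this stage.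

Step 6
Reactants: 12 2-[4-(benzyloxy)phenyl]-6-methoxy-5,7-bis(SEM-oxy)-4H-chromen-4-one
Product: 15 2-[4-(benzyloxy)phenyl]-3-hydroxy-6-methoxy-5,7-bis(SEM-oxy)-4H-chromen-4-one, via 3-lithioflavone 13 (not isolated), via flavone-3-boronate 14 (not isolated)
Conditions: LiN(i-Pr)2 (1.5 equiv), THF, −78 °C; B(OMe)3 (3 equiv), −78 to 0 °C; AcOH, 30% H2O2, 0 °C to rt
Reagents that add atoms: hydrogen peroxide, OO (supplies O3 of 15); trimethyl borate, COB(OC)OC (held in 14 only); lithium diisopropylamide, [Li+].CC(C)[N-]C(C)C (lithium of 13 only)
Why: C3–H is the most acidic C–H of 12 (vinylic, next to C4=O, with lithium chelated by the carbonyl oxygen) and is removed by the hindered amide at −78 °C; the vinyllithium is trapped on boron and peroxide oxidation with 1,2-shift from boron to oxygen gives the 3-hydroxyl. Lithiation, borylation and oxidation at C3 of flavones is a known route to flavonols, and the amide base is too weak to metalate next to the SEM ethers or at the benzylic CH2.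

Step 7
Reactants: 15 2-[4-(benzyloxy)phenyl]-3-hydroxy-6-methoxy-5,7-bis(SEM-oxy)-4H-chromen-4-one; 2 2-(trimethylsilyl)ethoxymethyl chloride
Product: 16 2-[4-(benzyloxy)phenyl]-6-methoxy-3,5,7-tris(SEM-oxy)-4H-chromen-4-one
Conditions: NaH (1.3 equiv), 2 (1.3 equiv), THF, 0 °C to rt
Reagents that add atoms: none
Why: O-alkylation of the flavonol oxyanion with the hard chloromethyl ether. Masking O3 leaves O4' as the only oxygen that can be freed and alkylated in the next two steps.

Step 8
Reactants: 16 2-[4-(benzyloxy)phenyl]-6-methoxy-3,5,7-tris(SEM-oxy)-4H-chromen-4-one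
Product: 17 2-(4-hydroxyphenyl)-6-methoxy-3,5,7-tris(SEM-oxy)-4H-chromen-4-one
Conditions: H2 (1 atm), 10% Pd/C, EtOAc–EtOH, rt
Reagents that add atoms: none
Why: Catalytic hydrogenolysis of the benzyl aryl ether. SEM ethers and the methyl ether are inert, and the tetrasubstituted, doubly oxygenated C2=C3 bond of the pyranone should not be reduced under one atmosphere of hydrogen.

Step 9
Reactants: 17 2-(4-hydroxyphenyl)-6-methoxy-3,5,7-tris(SEM-oxy)-4H-chromen-4-one; 18 prenyl bromide (1-bromo-3-methylbut-2-ene)
Product: 19 6-methoxy-2-[4-(3-methylbut-2-enyloxy)phenyl]-3,5,7-tris(SEM-oxy)-4H-chromen-4-one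
Conditions: K2CO3 (2 equiv), 18 (1.3 equiv), acetone, reflux
Reagents that add atoms: none
Why: Williamson etherification (SN2 at the primary allylic bromide) of the only free hydroxyl in the molecule. O-alkylation at the unhindered CH2 terminus is expected for a phenoxide under these conditions.

Step 10
Reactants: 19 6-methoxy-2-[4-(3-methylbut-2-enyloxy)phenyl]-3,5,7-tris(SEM-oxy)-4H-chromen-4-one
Product: 20 3,5,7-trihydroxy-6-methoxy-2-[4-(3-methylbut-2-enyloxy)phenyl]-4H-chromen-4-one (3,5,7-trihydroxy-6-methoxy-4'-prenyloxyflavone)
Conditions: Bu4NF (1 M in THF, 9 equiv), DMPU, 60 °C, argon; aq NH4Cl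
Reagents that add atoms: none
Why: Fluoride attacks silicon and each SEM group fragments to fluorotrimethylsilane, ethylene, formaldehyde and an aryloxide; all three oxygens are conjugated with the C4 carbonyl and are good leaving groups. The conditions are basic and non-reducing, so the prenyl ether should survive, and the temperature is far below that of an aryl prenyl ether Claisen rearrangement.

## Compound list

1 | 2-methoxyresorcinol (2-methoxybenzene-1,3-diol) | COc1c(O)cccc1O | starting material
2 | 2-(trimethylsilyl)ethoxymethyl chloride (SEM chloride) | C[Si](C)(C)CCOCCl | starting material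
3 | 2-methoxy-1,3-bis(SEM-oxy)benzene | COc1c(OCOCC[Si](C)(C)C)cccc1OCOCC[Si](C)(C)C | intermediate
4 | 2-[4-methoxy-3,5-bis(SEM-oxy)phenyl]-4,4,5,5-tetramethyl-1,3,2-dioxaborolane (not isolated) | COc1c(OCOCC[Si](C)(C)C)cc(B2OC(C)(C)C(C)(C)O2)cc1OCOCC[Si](C)(C)C | intermediate
5 | 4-methoxy-3,5-bis(SEM-oxy)phenol | COc1c(OCOCC[Si](C)(C)C)cc(O)cc1OCOCC[Si](C)(C)C | intermediate
6 | 2-iodo-4-methoxy-3,5-bis(SEM-oxy)phenol | COc1c(OCOCC[Si](C)(C)C)cc(O)c(I)c1OCOCC[Si](C)(C)C | intermediate
7 | 4-(benzyloxy)benzaldehyde | O=Cc1ccc(OCc2ccccc2)cc1 | starting material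
8 | 1-(benzyloxy)-4-ethynylbenzene | C#Cc1ccc(OCc2ccccc2)cc1 | intermediate
9 | carbon monoxide | [C-]#[O+] | starting material
10 | 3-[4-(benzyloxy)phenyl]-1-[2-hydroxy-5-methoxy-4,6-bis(SEM-oxy)phenyl]prop-2-yn-1-one (not isolated) | COc1c(OCOCC[Si](C)(C)C)cc(O)c(C(=O)C#Cc2ccc(OCc3ccccc3)cc2)c1OCOCC[Si](C)(C)C | intermediate
11 | (E)-3-[4-(benzyloxy)phenyl]-3-(diethylamino)-1-[2-hydroxy-5-methoxy-4,6-bis(SEM-oxy)phenyl]prop-2-en-1-one (not isolated; the geometry is lost on ring closure) | CCN(CC)/C(=C/C(=O)c1c(O)cc(OCOCC[Si](C)(C)C)c(OC)c1OCOCC[Si](C)(C)C)c1ccc(OCc2ccccc2)cc1 | intermediate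
12 | 2-[4-(benzyloxy)phenyl]-6-methoxy-5,7-bis(SEM-oxy)-4H-chromen-4-one | COc1c(OCOCC[Si](C)(C)C)cc2oc(-c3ccc(OCc4ccccc4)cc3)cc(=O)c2c1OCOCC[Si](C)(C)C | intermediate
13 | 2-[4-(benzyloxy)phenyl]-3-lithio-6-methoxy-5,7-bis(SEM-oxy)-4H-chromen-4-one (not isolated) | COc1c(OCOCC[Si](C)(C)C)cc2oc(-c3ccc(OCc4ccccc4)cc3)c([Li])c(=O)c2c1OCOCC[Si](C)(C)C | intermediate
14 | dimethyl {2-[4-(benzyloxy)phenyl]-6-methoxy-4-oxo-5,7-bis(SEM-oxy)-4H-chromen-3-yl}boronate (not isolated) | COc1c(OCOCC[Si](C)(C)C)cc2oc(-c3ccc(OCc4ccccc4)cc3)c(B(OC)OC)c(=O)c2c1OCOCC[Si](C)(C)C | intermediate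
15 | 2-[4-(benzyloxy)phenyl]-3-hydroxy-6-methoxy-5,7-bis(SEM-oxy)-4H-chromen-4-one | COc1c(OCOCC[Si](C)(C)C)cc2oc(-c3ccc(OCc4ccccc4)cc3)c(O)c(=O)c2c1OCOCC[Si](C)(C)C | intermediate
16 | 2-[4-(benzyloxy)phenyl]-6-methoxy-3,5,7-tris(SEM-oxy)-4H-chromen-4-one | COc1c(OCOCC[Si](C)(C)C)cc2oc(-c3ccc(OCc4ccccc4)cc3)c(OCOCC[Si](C)(C)C)c(=O)c2c1OCOCC[Si](C)(C)C | intermediate
17 | 2-(4-hydroxyphenyl)-6-methoxy-3,5,7-tris(SEM-oxy)-4H-chromen-4-one | COc1c(OCOCC[Si](C)(C)C)cc2oc(-c3ccc(O)cc3)c(OCOCC[Si](C)(C)C)c(=O)c2c1OCOCC[Si](C)(C)C | intermediate
18 | prenyl bromide (1-bromo-3-methylbut-2-ene) | CC(C)=CCBr | starting material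
19 | 6-methoxy-2-[4-(3-methylbut-2-enyloxy)phenyl]-3,5,7-tris(SEM-oxy)-4H-chromen-4-one | COc1c(OCOCC[Si](C)(C)C)cc2oc(-c3ccc(OCC=C(C)C)cc3)c(OCOCC[Si](C)(C)C)c(=O)c2c1OCOCC[Si](C)(C)C | intermediate
20 | 3,5,7-trihydroxy-6-methoxy-2-[4-(3-methylbut-2-enyloxy)phenyl]-4H-chromen-4-one | COc1c(O)cc2oc(-c3ccc(OCC=C(C)C)cc3)c(O)c(=O)c2c1O | target

## Step count and least certain steps

Total: 10 steps. Longest linear sequence: 9 steps (steps 1, 2, 3, 5, 6, 7, 8, 9, 10, starting from 1). Step 4 is a one-step side branch.

**Step 5 (key step).** The most likely failure is coupling of the aryl–palladium species with the alkyne before CO insertion, followed by five-membered closure of the phenol onto the alkyne. Aminocarbonylation of the aroyl-palladium species by the solvent amine and reductive loss of iodine are further risks, because oxidative addition at a crowded, electron-rich C–I bond is slow. The fallback leaves palladium and CO out and makes ynone 10 by carbonyl addition. It sets out from phenol 5 and alkyne 8 and comes back at 12. Magnesium-mediated ortho-formylation of 5 (MgCl2, Et3N, paraformaldehyde, MeCN, reflux; the two ortho positions are equivalent) should give 2-hydroxy-5-methoxy-4,6-bis(SEM-oxy)benzaldehyde F1. The lithium acetylide of 8 (n-BuLi, THF, −78 °C, 2.2 equiv, one equivalent taking the phenol proton) adds to F1 to give racemic 3-[4-(benzyloxy)phenyl]-1-[2-hydroxy-5-methoxy-4,6-bis(SEM-oxy)phenyl]prop-2-yn-1-ol F2. MnO2 in CH2Cl2 oxidises F2 to ynone 10, and Et2NH in EtOH converts 10 through 11 into 12.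

**Step 3.** A second iodination at the remaining ortho carbon, or oxidation of the para-methoxyphenol to a quinone by the iodinating agent, may compete because the ring is extremely electron-rich. The fallback replaces electrophilic substitution by directed ortho-metalation, which can introduce one iodine only. It sets out from 5 and comes back at 6. Diethylcarbamoyl chloride (NaH, THF) converts 5 into 4-methoxy-3,5-bis(SEM-oxy)phenyl N,N-diethylcarbamate F3. s-BuLi with TMEDA in THF at −78 °C metalates the carbon between the carbamate and an SEM ether, and I2 at −78 °C gives 2-iodo-4-methoxy-3,5-bis(SEM-oxy)phenyl N,N-diethylcarbamate F4. KOH in EtOH at reflux removes the carbamate to give 6.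

**Step 6.** The 3-lithio species 13 may fragment by beta-elimination of the O1 aryloxide (ring opening) if it warms before it is trapped, or metalation may be incomplete. The fallback oxidises the C2=C3 bond instead of the C3–H bond. It sets out from 12 and comes back at 15. Dimethyldioxirane in acetone–CH2Cl2 at 0 °C epoxidises the pyranone double bond to rac-(2R,3S)-2-[4-(benzyloxy)phenyl]-2,3-epoxy-6-methoxy-5,7-bis(SEM-oxy)chroman-4-one F5. A trace of p-TsOH opens the oxirane at C2, where the cation is stabilised by O1 and ring B, and loss of the C3 proton gives 15.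

**Step 10.** Cleavage of aryl SEM ethers by fluoride can be slow and stop at partly protected stages. The formaldehyde set free can hydroxymethylate the electron-rich C8 of the phenoxide, and the flavonol anion can be oxidised if air enters. The fallback exchanges the SEM groups for acetates before the prenyl ether exists, so the prenyl ether only meets mild base. It sets out from 15 and comes back at 20.
- HCl in MeOH at 40 °C removes both SEM groups to give 2-[4-(benzyloxy)phenyl]-3,5,7-trihydroxy-6-methoxy-4H-chromen-4-one F6.
- Ac2O, pyridine and catalytic DMAP give 2-[4-(benzyloxy)phenyl]-6-methoxy-4-oxo-4H-chromene-3,5,7-triyl triacetate F7.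
- H2 and Pd/C in EtOAc give 2-(4-hydroxyphenyl)-6-methoxy-4-oxo-4H-chromene-3,5,7-triyl triacetate F8.
- Mitsunobu etherification with 3-methylbut-2-en-1-ol, PPh3 and diisopropyl azodicarboxylate in THF at 0 °C gives 6-methoxy-2-[4-(3-methylbut-2-enyloxy)phenyl]-4-oxo-4H-chromene-3,5,7-triyl triacetate F9.
- K2CO3 in MeOH at 0 °C under argon cleaves the three acetates to give 20.

## Further compounds

F1 | step 5 | 2-hydroxy-5-methoxy-4,6-bis(SEM-oxy)benzaldehyde | COc1c(OCOCC[Si](C)(C)C)cc(O)c(C=O)c1OCOCC[Si](C)(C)C
F2 | step 5 | racemic 3-[4-(benzyloxy)phenyl]-1-[2-hydroxy-5-methoxy-4,6-bis(SEM-oxy)phenyl]prop-2-yn-1-ol (R enantiomer drawn) | COc1c(OCOCC[Si](C)(C)C)cc(O)c([C@H](O)C#Cc2ccc(OCc3ccccc3)cc2)c1OCOCC[Si](C)(C)C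
F3 | step 3 | 4-methoxy-3,5-bis(SEM-oxy)phenyl N,N-diethylcarbamate | CCN(CC)C(=O)Oc1cc(OCOCC[Si](C)(C)C)c(OC)c(OCOCC[Si](C)(C)C)c1
F4 | step 3 | 2-iodo-4-methoxy-3,5-bis(SEM-oxy)phenyl N,N-diethylcarbamate | CCN(CC)C(=O)Oc1cc(OCOCC[Si](C)(C)C)c(OC)c(OCOCC[Si](C)(C)C)c1I
F5 | step 6 | rac-(2R,3S)-2-[4-(benzyloxy)phenyl]-2,3-epoxy-6-methoxy-5,7-bis(SEM-oxy)chroman-4-one (cis-fused oxirane, one enantiomer drawn) | O=C1[C@@H]2O[C@]2(c2ccc(OCc3ccccc3)cc2)Oc2cc(OCOCC[Si](C)(C)C)c(OC)c(OCOCC[Si](C)(C)C)c21
F6 | step 10 | 2-[4-(benzyloxy)phenyl]-3,5,7-trihydroxy-6-methoxy-4H-chromen-4-one | COc1c(O)cc2oc(-c3ccc(OCc4ccccc4)cc3)c(O)c(=O)c2c1O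
F7 | step 10 | 2-[4-(benzyloxy)phenyl]-6-methoxy-4-oxo-4H-chromene-3,5,7-triyl triacetate | COc1c(OC(C)=O)cc2oc(-c3ccc(OCc4ccccc4)cc3)c(OC(C)=O)c(=O)c2c1OC(C)=O
F8 | step 10 | 2-(4-hydroxyphenyl)-6-methoxy-4-oxo-4H-chromene-3,5,7-triyl triacetate | COc1c(OC(C)=O)cc2oc(-c3ccc(O)cc3)c(OC(C)=O)c(=O)c2c1OC(C)=O
F9 | step 10 | 6-methoxy-2-[4-(3-methylbut-2-enyloxy)phenyl]-4-oxo-4H-chromene-3,5,7-triyl triacetate | COc1c(OC(C)=O)cc2oc(-c3ccc(OCC=C(C)C)cc3)c(OC(C)=O)c(=O)c2c1OC(C)=O
A1 | alternative 1 | 5,7-dihydroxy-6-methoxy-2-[4-(3-methylbut-2-enyloxy)phenyl]-3-(SEM-oxy)-4H-chromen-4-one | COc1c(O)cc2oc(-c3ccc(OCC=C(C)C)cc3)c(OCOCC[Si](C)(C)C)c(=O)c2c1O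
A2 | alternative 1 | methyl 2-methoxy-4-{6-[4-(3-methylbut-2-enyloxy)phenyl]-4-oxo-5-(SEM-oxy)-4H-pyran-2-yl}-3-oxobutanoate (racemic; the methoxy-bearing carbon is enolisable, so no configuration is assigned) | COC(=O)C(OC)C(=O)Cc1cc(=O)c(OCOCC[Si](C)(C)C)c(-c2ccc(OCC=C(C)C)cc2)o1
A3 | alternative 2 | rac-(2R,3R)-3-hydroxy-6-methoxy-2-[4-(3-methylbut-2-enyloxy)phenyl]-5,7-bis(SEM-oxy)chroman-4-one (trans) | O=C1c2c(OCOCC[Si](C)(C)C)c(OC)c(OCOCC[Si](C)(C)C)cc2O[C@H](c2ccc(OCC=C(C)C)cc2)[C@H]1O
A4 | alternative 2 | rac-(2R,3R)-3-[2-bromo-4-methoxy-3,5-bis(SEM-oxy)phenoxy]-2-hydroxy-N-methoxy-N-methyl-3-[4-(3-methylbut-2-enyloxy)phenyl]propanamide | CON(C)C(=O)[C@H](O)[C@H](Oc1cc(OCOCC[Si](C)(C)C)c(OC)c(OCOCC[Si](C)(C)C)c1Br)c1ccc(OCC=C(C)C)cc1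
A5 | alternative 3 | 2-(4-hydroxyphenyl)-6-methoxy-3,5,7-tris(SEM-oxy)-4H-chromen-4-one (identical with 17) | COc1c(OCOCC[Si](C)(C)C)cc2oc(-c3ccc(O)cc3)c(OCOCC[Si](C)(C)C)c(=O)c2c1OCOCC[Si](C)(C)C
A6 | alternative 3 | 2-ethynyl-6-methoxy-3,5,7-tris(SEM-oxy)-4H-chromen-4-one | C#Cc1oc2cc(OCOCC[Si](C)(C)C)c(OC)c(OCOCC[Si](C)(C)C)c2c(=O)c1OCOCC[Si](C)(C)C
A7 | alternative 3 | (E)-1-methoxy-3-(trimethylsilyloxy)buta-1,3-diene | CO/C=C/C(=C)O[Si](C)(C)C
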